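**Retrosynthetic overview**
1. The target is the penta-O-methyl ether 11 after one global demethylation.
2. The C8–O–C4' diaryl ether is cut by an Ullmann coupling: 8-hydroxyisoflavone 6 (nucleophile) plus 4'-iodo-8-chloroisoflavone 10 (electrophile).
3. Each isoflavone comes from a fully substituted phenol and an arylacetic acid: BF3-mediated ortho-acylation, then one-carbon insertion and closure of ring C.
4. Regiochemistry is fixed by the phenols: 2-chloro-3,5-dimethoxyphenol puts Cl at C8; 3,5-dimethoxycatechol (Dakin oxidation of 4,6-dimethoxysalicylaldehyde) puts OH at C8.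
5. Ring order: ring C of the genistein half and ring C of the chloro half are built separately, then the ether is formed, then deprotection.

Assumption: the target has no stereocentre and no hindered axis, so it is achiral and no stereocontrol is needed; 2-chloro-3,5-dimethoxyphenol is taken as a catalogue compound.

**Route**

Step 1
Reactants: 1 2-hydroxy-4,6-dimethoxybenzaldehyde
Product: 3 3,5-dimethoxybenzene-1,2-diol, via aryl formate 2 (not isolated)
Conditions: 30% H2O2, NaOH, H2O/THF, 0 °C to rt, N2; then aq. HCl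
Reagents that add atoms: hydrogen peroxide, OO
Why: Dakin oxidation, in which hydroperoxide adds to the aldehyde, the electron-rich ortho-hydroxyaryl group migrates to oxygen to give the aryl formate and this is saponified in situ to the catechol; no stereocentre is formed.

Step 2
Reactants: 3 3,5-dimethoxybenzene-1,2-diol; 4 2-(4-methoxyphenyl)acetic acid
Product: 6 8-hydroxy-5,7-dimethoxy-3-(4-methoxyphenyl)-4H-chromen-4-one, via catechol deoxybenzoin 5 (not isolated)
Conditions: BF3·OEt2 (neat), 85 °C, Ar; then DMF, MsCl, 50 to 75 °C; H2O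
Reagents that add atoms: N,N-dimethylformamide, CN(C)C=O
Why: Friedel–Crafts ortho-acylation at C6, the only free position next to a hydroxyl, gives the chelated deoxybenzoin, whose methylene is formylated by the DMF/MsCl Vilsmeier-type reagent and closes onto the only ortho-hydroxyl (deoxybenzoin isoflavone synthesis), leaving the neighbouring hydroxyl as the free 8-OH; no stereocentre is formed.

Step 3
Reactants: 7 2-chloro-3,5-dimethoxyphenol; 8 2-(4-iodophenyl)acetic acid
Product: 10 8-chloro-3-(4-iodophenyl)-5,7-dimethoxy-4H-chromen-4-one, via chloro deoxybenzoin 9 (not isolated)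
Conditions: BF3·OEt2 (neat), 85 °C, Ar; then DMF, MsCl, 50 to 75 °C; H2O
Reagents that add atoms: N,N-dimethylformamide, CN(C)C=O
Why: The same Friedel–Crafts ortho-acylation and Vilsmeier-type formylation–cyclisation, in which the single phenolic OH of 7 directs the acyl group to C6 and is the only oxygen that can close ring C, so chlorine ends at C8 and the aryl iodide is untouched; no stereocentre is formed.

Step 4
Reactants: 6 8-hydroxy-5,7-dimethoxy-3-(4-methoxyphenyl)-4H-chromen-4-one; 10 8-chloro-3-(4-iodophenyl)-5,7-dimethoxy-4H-chromen-4-one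
Product: 11 8-chloro-3-[4-({5,7-dimethoxy-3-(4-methoxyphenyl)-4-oxo-4H-chromen-8-yl}oxy)phenyl]-5,7-dimethoxy-4H-chromen-4-one
Conditions: CuI (10 mol%), picolinic acid (20 mol%), K3PO4, DMSO, 90 °C, Ar
Reagents that add atoms: none
Why: Ullmann-type copper-catalysed C–O coupling, in which the 8-OH of 6 is the only free hydroxyl and is not conjugated to the pyranone carbonyl, the aryl iodide of 10 reacts far faster than its hindered aryl chloride, and the picolinic acid ligand tolerates 2,6-disubstituted phenols; no stereocentre is formed.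

Step 5
Reactants: 11 8-chloro-3-[4-({5,7-dimethoxy-3-(4-methoxyphenyl)-4-oxo-4H-chromen-8-yl}oxy)phenyl]-5,7-dimethoxy-4H-chromen-4-one
Product: 12 8-chloro-3-[4-({5,7-dihydroxy-3-(4-hydroxyphenyl)-4-oxo-4H-chromen-8-yl}oxy)phenyl]-5,7-dihydroxy-4H-chromen-4-one
Conditions: BBr3 (excess), CH2Cl2, −78 °C to rt; then H2O
Reagents that add atoms: none
Why: Lewis-acid aryl methyl ether cleavage, in which BBr3 coordinates each methoxy oxygen and bromide removes the methyl group by SN2, while the diaryl ether, the aryl chloride and both pyranone rings are inert under anhydrous conditions that cause no ring-opening isomerisation; the product is achiral.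

**Compound list**
1 | 2-hydroxy-4,6-dimethoxybenzaldehyde | COc1cc(O)c(C=O)c(OC)c1 | starting material
2 | 2-hydroxy-4,6-dimethoxyphenyl formate | COc1cc(O)c(OC=O)c(OC)c1 | intermediate
3 | 3,5-dimethoxybenzene-1,2-diol | COc1cc(O)c(O)c(OC)c1 | intermediate
4 | 2-(4-methoxyphenyl)acetic acid | COc1ccc(CC(=O)O)cc1 | starting material
5 | 1-(2,3-dihydroxy-4,6-dimethoxyphenyl)-2-(4-methoxyphenyl)ethan-1-one | COc1ccc(CC(=O)c2c(O)c(O)c(OC)cc2OC)cc1 | intermediate
6 | 8-hydroxy-5,7-dimethoxy-3-(4-methoxyphenyl)-4H-chromen-4-one | COc1ccc(-c2coc3c(O)c(OC)cc(OC)c3c2=O)cc1 | intermediate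
7 | 2-chloro-3,5-dimethoxyphenol | COc1cc(O)c(Cl)c(OC)c1 | starting material
8 | 2-(4-iodophenyl)acetic acid | OC(=O)Cc1ccc(I)cc1 | starting material
9 | 1-(3-chloro-2-hydroxy-4,6-dimethoxyphenyl)-2-(4-iodophenyl)ethan-1-one | COc1cc(OC)c(C(=O)Cc2ccc(I)cc2)c(O)c1Cl | intermediate
10 | 8-chloro-3-(4-iodophenyl)-5,7-dimethoxy-4H-chromen-4-one | COc1cc(OC)c2c(=O)c(-c3ccc(I)cc3)coc2c1Cl | intermediate
11 | 8-chloro-3-[4-({5,7-dimethoxy-3-(4-methoxyphenyl)-4-oxo-4H-chromen-8-yl}oxy)phenyl]-5,7-dimethoxy-4H-chromen-4-one | COc1ccc(-c2coc3c(Oc4ccc(-c5coc6c(Cl)c(OC)cc(OC)c6c5=O)cc4)c(OC)cc(OC)c3c2=O)cc1 | intermediate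
12 | 8-chloro-3-[4-({5,7-dihydroxy-3-(4-hydroxyphenyl)-4-oxo-4H-chromen-8-yl}oxy)phenyl]-5,7-dihydroxy-4H-chromen-4-one | O=c1c(-c2ccc(Oc3c(O)cc(O)c4c(=O)c(-c5ccc(O)cc5)coc34)cc2)coc2c(Cl)c(O)cc(O)c12 | target

**Totals**
Total step count: 5. Longest linear sequence: 4 (steps 1, 2, 4, 5).

**Steps most likely to fail**

Step 2. The free catechol may be tied up by BF3 or by the DMF/MsCl reagent, or acylate at the wrong carbon. The fallback forms the diaryl ether before ring C of the genistein half; it sets out from 1 (using 10 and 4) and comes back at 11. Benzylation of 1 (BnBr, K2CO3, DMF) gives 2-(benzyloxy)-4,6-dimethoxybenzaldehyde F1. Baeyer–Villiger oxidation with mCPBA gives 2-(benzyloxy)-4,6-dimethoxyphenyl formate F2, which is methanolysed in the same flask (catalytic K2CO3, MeOH) to 2-(benzyloxy)-4,6-dimethoxyphenol F3. Coupling of F3 with 10 under the step 4 conditions gives 3-{4-[2-(benzyloxy)-4,6-dimethoxyphenoxy]phenyl}-8-chloro-5,7-dimethoxy-4H-chromen-4-one F4. Hydrogenolysis (H2, Pd/C, EtOAc, rt) gives 8-chloro-3-[4-(2-hydroxy-4,6-dimethoxyphenoxy)phenyl]-5,7-dimethoxy-4H-chromen-4-one F5. Acylation of F5 with 4 in BF3·OEt2 gives 8-chloro-3-[4-(2-hydroxy-4,6-dimethoxy-3-[(4-methoxyphenyl)acetyl]phenoxy)phenyl]-5,7-dimethoxy-4H-chromen-4-one F6, which is closed with DMF/MsCl in the same flask to 11. Here the aryloxy group already sits between the free OH and a methoxy group, so no catechol is ever exposed to the acylation.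

Step 4. The copper coupling of a 2,6-dioxygenated phenol may be slow on these chelating chromones. The fallback replaces copper catalysis by metal-free arylation with a diaryliodonium salt; it sets out from 10 and comes back at 11. Oxidation of 10 with mCPBA and TsOH·H2O in MeCN, then trapping with 1,3,5-trimethoxybenzene, gives [4-(8-chloro-5,7-dimethoxy-4-oxo-4H-chromen-3-yl)phenyl](2,4,6-trimethoxyphenyl)iodonium 4-methylbenzenesulfonate F7. Treating phenol 6 with F7 and K2CO3 in MeCN at 60 °C gives 11 by ligand coupling at trivalent iodine. The trimethoxyphenyl group is the non-transferred ligand, and such arylations tolerate hindered phenols.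

Step 5. Five-fold demethylation may stall at partly methylated material that precipitates as boron complexes. The fallback is a two-stage deprotection with a change of mechanism; it sets out from 11 and comes back at 12. BCl3 (CH2Cl2, 0 °C) cleaves only the two chelated peri methyl ethers to give 8-chloro-5-hydroxy-3-[4-({5-hydroxy-7-methoxy-3-(4-methoxyphenyl)-4-oxo-4H-chromen-8-yl}oxy)phenyl]-7-methoxy-4H-chromen-4-one F8. AlCl3 with EtSH (CH2Cl2, 0 °C to rt) then removes the remaining three methyl groups from F8 by thiol SN2 attack to give 12.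

**Further compounds**
F1 | step 2 | 2-(benzyloxy)-4,6-dimethoxybenzaldehyde | COc1cc(OCc2ccccc2)c(C=O)c(OC)c1
F2 | step 2 | 2-(benzyloxy)-4,6-dimethoxyphenyl formate | COc1cc(OCc2ccccc2)c(OC=O)c(OC)c1
F3 | step 2 | 2-(benzyloxy)-4,6-dimethoxyphenol | COc1cc(OCc2ccccc2)c(O)c(OC)c1
F4 | step 2 | 3-{4-[2-(benzyloxy)-4,6-dimethoxyphenoxy]phenyl}-8-chloro-5,7-dimethoxy-4H-chromen-4-one | COc1cc(OCc2ccccc2)c(Oc2ccc(-c3coc4c(Cl)c(OC)cc(OC)c4c3=O)cc2)c(OC)c1
F5 | step 2 | 8-chloro-3-[4-(2-hydroxy-4,6-dimethoxyphenoxy)phenyl]-5,7-dimethoxy-4H-chromen-4-one | COc1cc(O)c(Oc2ccc(-c3coc4c(Cl)c(OC)cc(OC)c4c3=O)cc2)c(OC)c1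
F6 | step 2 | 8-chloro-3-[4-(2-hydroxy-4,6-dimethoxy-3-[(4-methoxyphenyl)acetyl]phenoxy)phenyl]-5,7-dimethoxy-4H-chromen-4-one | COc1ccc(CC(=O)c2c(OC)cc(OC)c(Oc3ccc(-c4coc5c(Cl)c(OC)cc(OC)c5c4=O)cc3)c2O)cc1
F7 | step 4 | [4-(8-chloro-5,7-dimethoxy-4-oxo-4H-chromen-3-yl)phenyl](2,4,6-trimethoxyphenyl)iodonium 4-methylbenzenesulfonate | COc1cc(OC)c([I+]c2ccc(-c3coc4c(Cl)c(OC)cc(OC)c4c3=O)cc2)c(OC)c1.Cc1ccc(S(=O)(=O)[O-])cc1
F8 | step 5 | 8-chloro-5-hydroxy-3-[4-({5-hydroxy-7-methoxy-3-(4-methoxyphenyl)-4-oxo-4H-chromen-8-yl}oxy)phenyl]-7-methoxy-4H-chromen-4-one | COc1ccc(-c2coc3c(Oc4ccc(-c5coc6c(Cl)c(OC)cc(O)c6c5=O)cc4)c(OC)cc(O)c3c2=O)cc1
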